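Ring C is closed by making C4–C4a and O1–C8a together, with ring A entering not as an arene but as 2-(1,1-dimethylallyl)-1,4-benzoquinone. The para relationship of C7–OH and C4a in ring A maps onto the two quinone carbonyls, and C8a is the β-carbon of the unsubstituted enone arm. A γ-lithio alkoxide, made from an enantiopure (S)-3-iodo-1-arylpropan-1-ol that already carries the complete ring B, adds through carbon to the C4a carbonyl and then through oxygen to C8a in one pot; the bulky C6 substituent directs both events. Dehydrative aromatisation then restores ring A with its free C7 phenol, and a final desilylation gives Kazinol H.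

Key step: step 12

Remarks on the chemistry:
- Ar = 2,2-dimethyl-5-(3-methylbut-2-en-1-yl)-8-[(triisopropylsilyl)oxy]-2H-chromen-6-yl (ring B with its chromene, prenyl group and silyl-protected phenol).
- Compound 16 is expected as the two cis-fused C4a/C8a diastereomers. Both converge in step 13, so these two centres are left open in its SMILES.
- (S)-HYTRA [(S)-2-hydroxy-1,2,2-triphenylethyl acetate], tributyl(3-methylbut-2-en-1-yl)stannane and the Burgess reagent are taken as purchased.

Step 1
Reactants: 1 4-methoxyphenol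
Product: 2 1-methoxy-4-[(3-methylbut-2-en-1-yl)oxy]benzene
Conditions: prenyl bromide, K2CO3, acetone, reflux
Reagents that add atoms: prenyl bromide, CC(C)=CCBr
Why: Williamson etherification, the phenoxide displacing the primary allylic bromide by SN2.

Step 2
Reactants: 2 1-methoxy-4-[(3-methylbut-2-en-1-yl)oxy]benzene
Product: 3 4-methoxy-2-(2-methylbut-3-en-2-yl)phenol
Conditions: N,N-diethylaniline, 190 °C
Reagents that add atoms: none
Why: Aromatic Claisen rearrangement, which should deliver the dimethyl-substituted allyl terminus to an ortho carbon (the two are equivalent) while the methoxy group blocks onward migration to the para position.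

Step 3
Reactants: 3 4-methoxy-2-(2-methylbut-3-en-2-yl)phenol
Product: 4 2-(2-methylbut-3-en-2-yl)cyclohexa-2,5-diene-1,4-dione
Conditions: PhI(OAc)2, MeCN/H2O, 0 °C
Reagents that add atoms: water, O
Why: Oxidative demethylation of a p-methoxyphenol, in which water adds to the para carbon of the oxidised phenol and methanol leaves to give the quinone, the isolated vinyl group being inert.

Step 4
Reactants: 5 2-bromo-4,5-dimethoxybenzaldehyde
Product: 6 2-bromo-4,5-dihydroxybenzaldehyde
Conditions: BBr3, CH2Cl2, −78 °C to rt; H2O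
Reagents that add atoms: none
Why: Lewis-acid cleavage of both aryl methyl ethers by BBr3, done before any acid-sensitive group is present.

Step 5
Reactants: 6 2-bromo-4,5-dihydroxybenzaldehyde
Product: 7 2-bromo-5-hydroxy-4-[(2-methylbut-3-yn-2-yl)oxy]benzaldehyde
Conditions: 3-chloro-3-methylbut-1-yne (1.05 equiv), K2CO3 (1.0 equiv), KI, CuI (cat.), acetone, 55 °C
Reagents that add atoms: 3-chloro-3-methylbut-1-yne, C#CC(C)(C)Cl
Why: Copper-assisted propargylic O-alkylation, selective because the 4-OH para to the formyl group is the more acidic phenol and is the one deprotonated by a single equivalent of base.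

Step 6
Reactants: 7 2-bromo-5-hydroxy-4-[(2-methylbut-3-yn-2-yl)oxy]benzaldehyde
Product: 8 5-bromo-8-hydroxy-2,2-dimethyl-2H-chromene-6-carbaldehyde
Conditions: N,N-diethylaniline, 190 °C
Reagents that add atoms: none
Why: Propargyl Claisen rearrangement to the only free ortho carbon, followed by a 1,5-hydrogen shift and oxa-6π electrocyclisation, should build the 2,2-dimethylchromene next to the bromine.

Step 7
Reactants: 8 5-bromo-8-hydroxy-2,2-dimethyl-2H-chromene-6-carbaldehyde
Product: 9 5-bromo-2,2-dimethyl-8-[(triisopropylsilyl)oxy]-2H-chromene-6-carbaldehyde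
Conditions: TIPSCl, imidazole, DMF, rt
Reagents that add atoms: chlorotriisopropylsilane, CC(C)[Si](Cl)(C(C)C)C(C)C
Why: Silyl ether formation gives a phenol protection that should survive organolithium, hydride and mild base and is removed by fluoride at the end.

Step 8
Reactants: 9 5-bromo-2,2-dimethyl-8-[(triisopropylsilyl)oxy]-2H-chromene-6-carbaldehyde
Product: 10 2,2-dimethyl-5-(3-methylbut-2-en-1-yl)-8-[(triisopropylsilyl)oxy]-2H-chromene-6-carbaldehyde (Ar–CHO)
Conditions: tributyl(3-methylbut-2-en-1-yl)stannane, Pd(PPh3)4 (cat.), DMF, 100 °C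
Reagents that add atoms: tributyl(3-methylbut-2-en-1-yl)stannane, CCCC[Sn](CCCC)(CCCC)CC=C(C)C
Why: Stille coupling, in which the formyl group activates the ortho C–Br bond for oxidative addition and reductive elimination from the less hindered allyl terminus should give the linear prenyl group.

Step 9
Reactants: 10 Ar–CHO
Product: 11 (1S)-2-hydroxy-1,2,2-triphenylethyl (3S)-3-hydroxy-3-Ar-propanoate
Conditions: (S)-HYTRA, LDA (2.1 equiv), THF, −78 to 0 °C; then 10, −100 °C; aq NH4Cl
Reagents that add atoms: (S)-2-hydroxy-1,2,2-triphenylethyl acetate, CC(=O)O[C@@H](c1ccccc1)C(O)(c1ccccc1)c1ccccc1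
Why: HYTRA acetate aldol addition, in which the doubly lithiated (S)-auxiliary enolate should attack one aldehyde face to set the (3S)-carbinol (the later C2), the minor diastereomer being removable by chromatography or crystallisation while the auxiliary is attached.

Step 10
Reactants: 11 (1S)-2-hydroxy-1,2,2-triphenylethyl (3S)-3-hydroxy-3-Ar-propanoate
Product: 12 (1S)-1-Ar-propane-1,3-diol
Conditions: LiAlH4, THF, 0 °C; aqueous work-up
Reagents that add atoms: none
Why: Hydride reduction of the ester gives the primary alcohol and releases the auxiliary diol without touching the carbinol centre.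

Step 11
Reactants: 12 (1S)-1-Ar-propane-1,3-diol
Product: 13 (1S)-3-iodo-1-Ar-propan-1-ol
Conditions: I2, PPh3, imidazole, CH2Cl2, −20 to 0 °C
Reagents that add atoms: iodine, II
Why: Appel-type iodination, in which the iodophosphonium reagent should activate the unhindered primary hydroxyl faster than the ortho-flanked secondary benzylic one and iodide displaces it by SN2, leaving the stereocentre alone.

Step 12
Reactants: 13 (1S)-3-iodo-1-Ar-propan-1-ol; 4 2-(2-methylbut-3-en-2-yl)cyclohexa-2,5-diene-1,4-dione
Product: 16 (2S)-2-Ar-4a-hydroxy-6-(2-methylbut-3-en-2-yl)-2,3,4,4a,8,8a-hexahydro-7H-chromen-7-one (cis-fused), via lithio alkoxide 14 (not isolated), via quinol dialkoxide 15 (not isolated)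
Conditions: t-BuLi (3.1 equiv), Et2O/pentane, −78 °C; cannulate into 4 (1.2 equiv) in THF, −78 °C; MeOH, −78 to 0 °C; aq NH4Cl
Reagents that add atoms: none
Why: Deprotonation of the hydroxyl and iodine–lithium exchange give the γ-lithio alkoxide 14, whose carbanion adds 1,2 to the C4a carbonyl of 4 (alkyllithium addition to a quinone giving a p-quinol, the closest known reaction type), forming C4–C4a in dialkoxide 15. Once methanol supplies a proton shuttle, the secondary alkoxide adds to C8a, the β-carbon of the unsubstituted enone arm, in a 6-exo-trig oxa-Michael closure that forms O1–C8a and ring C, as known for alkoxide cyclisations of p-quinols. The new centres C4a and C8a are not controlled relative to C2, only the cis ring fusion is imposed by the tether, and both are erased in step 13, while C2 is not touched. The step needs carbonyl selectivity (C4a over C7) and arm selectivity (C8a over C5): the 1,1-dimethylallyl group on C6 flanks the C7 carbonyl and sits on the α-carbon of the other enone arm, so both should fall to the unhindered positions. Inverse addition at −78 °C should favour 1,2-addition over electron transfer and conjugate addition.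

Step 13
Reactants: 16 (2S)-2-Ar-4a-hydroxy-6-(2-methylbut-3-en-2-yl)-2,3,4,4a,8,8a-hexahydro-7H-chromen-7-one
Product: 18 (2S)-2-Ar-6-(2-methylbut-3-en-2-yl)chroman-7-ol, via dienone 17 (not isolated)
Conditions: Burgess reagent, THF, rt to 50 °C
Reagents that add atoms: none
Why: Burgess dehydration, in which the tertiary C4a sulfamate should eliminate syn with the cis C8a–H to give dienone 17, whose enolisation to the phenol is driven by aromatisation and erases both uncontrolled centres while leaving C2 untouched.

Step 14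
Reactants: 18 (2S)-2-Ar-6-(2-methylbut-3-en-2-yl)chroman-7-ol
Product: 19 Kazinol H
Conditions: TBAF, AcOH, THF, 0 °C
Reagents that add atoms: none
Why: Fluoride desilylation of the aryl triisopropylsilyl ether, buffered with acetic acid so that the electron-rich phenoxide is not exposed to base or air oxidation.

Compound list
1 | 4-methoxyphenol | COc1ccc(O)cc1 | starting material
2 | 1-methoxy-4-[(3-methylbut-2-en-1-yl)oxy]benzene | COc1ccc(OCC=C(C)C)cc1 | intermediate
3 | 4-methoxy-2-(2-methylbut-3-en-2-yl)phenol | COc1ccc(O)c(C(C)(C)C=C)c1 | intermediate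
4 | 2-(2-methylbut-3-en-2-yl)cyclohexa-2,5-diene-1,4-dione | C=CC(C)(C)C1=CC(=O)C=CC1=O | intermediate
5 | 2-bromo-4,5-dimethoxybenzaldehyde | COc1cc(Br)c(C=O)cc1OC | starting material
6 | 2-bromo-4,5-dihydroxybenzaldehyde | O=Cc1cc(O)c(O)cc1Br | intermediate
7 | 2-bromo-5-hydroxy-4-[(2-methylbut-3-yn-2-yl)oxy]benzaldehyde | O=Cc1cc(O)c(OC(C)(C)C#C)cc1Br | intermediate
8 | 5-bromo-8-hydroxy-2,2-dimethyl-2H-chromene-6-carbaldehyde | O=Cc1cc(O)c2OC(C)(C)C=Cc2c1Br | intermediate
9 | 5-bromo-2,2-dimethyl-8-[(triisopropylsilyl)oxy]-2H-chromene-6-carbaldehyde | O=Cc1cc(O[Si](C(C)C)(C(C)C)C(C)C)c2OC(C)(C)C=Cc2c1Br | intermediate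
10 | 2,2-dimethyl-5-(3-methylbut-2-en-1-yl)-8-[(triisopropylsilyl)oxy]-2H-chromene-6-carbaldehyde | O=Cc1cc(O[Si](C(C)C)(C(C)C)C(C)C)c2OC(C)(C)C=Cc2c1CC=C(C)C | intermediate
11 | (1S)-2-hydroxy-1,2,2-triphenylethyl (3S)-3-hydroxy-3-Ar-propanoate | O[C@H](c1cc(O[Si](C(C)C)(C(C)C)C(C)C)c2OC(C)(C)C=Cc2c1CC=C(C)C)CC(=O)O[C@@H](c1ccccc1)C(O)(c1ccccc1)c1ccccc1 | intermediate
12 | (1S)-1-Ar-propane-1,3-diol | O[C@H](c1cc(O[Si](C(C)C)(C(C)C)C(C)C)c2OC(C)(C)C=Cc2c1CC=C(C)C)CCO | intermediate
13 | (1S)-3-iodo-1-Ar-propan-1-ol | O[C@H](c1cc(O[Si](C(C)C)(C(C)C)C(C)C)c2OC(C)(C)C=Cc2c1CC=C(C)C)CCI | intermediate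
14 | lithium (1S)-3-lithio-1-Ar-propan-1-olate | [Li]CC[C@H](O[Li])c1cc(O[Si](C(C)C)(C(C)C)C(C)C)c2OC(C)(C)C=Cc2c1CC=C(C)C | intermediate
15 | 4-hydroxy-4-[(3S)-3-hydroxy-3-Ar-propyl]-2-(2-methylbut-3-en-2-yl)cyclohexa-2,5-dien-1-one (present in the flask as its lithium alkoxides) | O=C1C=CC(O)(CC[C@H](O)c2cc(O[Si](C(C)C)(C(C)C)C(C)C)c3OC(C)(C)C=Cc3c2CC=C(C)C)C=C1C(C)(C)C=C | intermediate
16 | (2S)-2-Ar-4a-hydroxy-6-(2-methylbut-3-en-2-yl)-2,3,4,4a,8,8a-hexahydro-7H-chromen-7-one, cis-fused, both C4a/C8a diastereomers | O=C1CC2O[C@H](c3cc(O[Si](C(C)C)(C(C)C)C(C)C)c4OC(C)(C)C=Cc4c3CC=C(C)C)CCC2(O)C=C1C(C)(C)C=C | intermediate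
17 | (2S)-2-Ar-6-(2-methylbut-3-en-2-yl)-2,3,4,8-tetrahydro-7H-chromen-7-one (keto tautomer of 18) | O=C1CC2=C(CC[C@@H](c3cc(O[Si](C(C)C)(C(C)C)C(C)C)c4OC(C)(C)C=Cc4c3CC=C(C)C)O2)C=C1C(C)(C)C=C | intermediate
18 | (2S)-2-Ar-6-(2-methylbut-3-en-2-yl)chroman-7-ol | C=CC(C)(C)c1cc2c(cc1O)O[C@H](c1cc(O[Si](C(C)C)(C(C)C)C(C)C)c3c(c1CC=C(C)C)C=CC(C)(C)O3)CC2 | intermediate
19 | Kazinol H, (2S)-2-[8-hydroxy-2,2-dimethyl-5-(3-methylbut-2-en-1-yl)-2H-chromen-6-yl]-6-(2-methylbut-3-en-2-yl)chroman-7-ol | C=CC(C)(C)c1cc2c(cc1O)O[C@H](c1cc(O)c3c(c1CC=C(C)C)C=CC(C)(C)O3)CC2 | target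

Total step count: 14. Longest linear sequence: 11 steps (steps 4 to 14, from 5); the quinone 4 is made in 3 steps and joins at step 12.

Steps most likely to fail

Step 12. Single-electron transfer from the alkyllithium to the quinone (reduction instead of addition), conjugate addition, or poor reactivity of the aggregated dianion could consume both partners before the carbonyl addition. The fallback sets out from 13 (with 4) and returns at 16, staging the two bond formations with a protected, less reducing nucleophile. The hydroxyl of 13 is silylated (TESCl, imidazole, CH2Cl2) to the (S)-triethylsilyl ether F1. Iodine–lithium exchange (t-BuLi, Et2O, −78 °C) and transmetalation with anhydrous CeCl3 in THF give an organocerium reagent that should add cleanly to the C4a carbonyl of 4, and the quinol triethylsilyl ether F2 is isolated. PPTS in MeOH at rt removes the alkyl silyl group while the aryl silyl ether stays, giving 15, which closes by oxa-Michael addition to 16 with catalytic K2CO3 in MeOH.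

Step 13. Ring opening by retro-oxa-Michael reaction under the amine that is released, elimination toward C4 to a non-aromatic dienone, or sulfamoylation of the phenol as it forms could divert the dehydration. The fallback sets out from 16 and returns at 19. TMSOTf and Et3N in CH2Cl2 (−78 to 0 °C) convert the ketone into its silyl dienol ether; the allylic C4a–O bond then ionises to an arenium-type cation that loses the C8a proton, giving the aryl trimethylsilyl ether F3. The TBAF/AcOH treatment of step 14 removes both silyl groups from F3 to give 19 directly.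

Step 8. Slow transmetalation at the aryl–palladium centre flanked by two ortho substituents, allyl transposition to the 1,1-dimethylallyl isomer, or protodebromination could erode the coupling. The fallback sets out from 9 and returns at 10, replacing the cross-coupling with an aryl anion alkylation. The aldehyde is masked (HC(OMe)3, PPTS, MeOH) as the dimethyl acetal F4. Bromine–lithium exchange (n-BuLi, THF, −78 °C), transmetalation with CuBr·SMe2 and alkylation with prenyl bromide give the prenylated acetal F5. PPTS in acetone/H2O releases 10.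

Further compounds
F1 | step 12 | triethyl{[(1S)-3-iodo-1-Ar-propyl]oxy}silane | CC[Si](CC)(CC)O[C@H](c1cc(O[Si](C(C)C)(C(C)C)C(C)C)c2OC(C)(C)C=Cc2c1CC=C(C)C)CCI
F2 | step 12 | 4-hydroxy-2-(2-methylbut-3-en-2-yl)-4-[(3S)-3-Ar-3-(triethylsilyloxy)propyl]cyclohexa-2,5-dien-1-one | O=C1C=CC(O)(CC[C@H](O[Si](CC)(CC)CC)c2cc(O[Si](C(C)C)(C(C)C)C(C)C)c3OC(C)(C)C=Cc3c2CC=C(C)C)C=C1C(C)(C)C=C
F3 | step 13 | {[(2S)-2-Ar-6-(2-methylbut-3-en-2-yl)chroman-7-yl]oxy}trimethylsilane | C=CC(C)(C)c1cc2c(cc1O[Si](C)(C)C)O[C@H](c1cc(O[Si](C(C)C)(C(C)C)C(C)C)c3c(c1CC=C(C)C)C=CC(C)(C)O3)CC2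
F4 | step 8 | {[5-bromo-6-(dimethoxymethyl)-2,2-dimethyl-2H-chromen-8-yl]oxy}triisopropylsilane | COC(OC)c1cc(O[Si](C(C)C)(C(C)C)C(C)C)c2OC(C)(C)C=Cc2c1Br
F5 | step 8 | {[6-(dimethoxymethyl)-2,2-dimethyl-5-(3-methylbut-2-en-1-yl)-2H-chromen-8-yl]oxy}triisopropylsilane | COC(OC)c1cc(O[Si](C(C)C)(C(C)C)C(C)C)c2OC(C)(C)C=Cc2c1CC=C(C)C
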